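**Plan**

- Retrosynthesis: the ester C–O bond to linoleic acid is cut first, then the pyrrole ring is opened at N1–C2 and C3–C3a, which leaves 2-iodo-5-prenylaniline and a five-membered lactol.
- Enabling feature: C3 of the pyrrole ring (N1, C2, C3, C3a, C7a) bears the only stereocentre, a CH whose three carbon arms (CH2O, C(CH3)2OH and the C3–C2 unit) are the hydroxymethyl, dimethylcarbinol and CH2–C=O arms of a lactone derived from terebic acid; C2 and C3 can therefore be supplied as an aldehyde carbon and its α-carbon.
- Forward: terebic acid is resolved, reduced, silylated and reduced to lactol 7; 4-bromo-2-nitroaniline is prenylated, its NH2 exchanged for iodine and its nitro group reduced to give aniline 13.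
- Annulation of 13 with 7 builds the pyrrole ring onto the benzene ring (the only ring formed); desilylation and acylation of the primary hydroxyl with linoleic acid complete the chain.
- Stereochemistry: the single (R)-centre is that of (S)-terebic acid from a salt resolution and takes no part in any bond formation after step 3; the (9Z,12Z)-diene comes with linoleic acid.

Key step: step 9

Assumption: the enantiomer of 1-phenylethylamine whose less soluble salt with terebic acid holds the (S)-acid is fixed in a first crystallisation and the route is written for it, the configuration of salt 3 being settled by X-ray analysis with the amine as internal reference.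

**Route**

Step 1
Reactants: 1 racemic terebic acid (2,2-dimethyl-5-oxooxolane-3-carboxylic acid); 2 1-phenylethylamine, using the enantiomer that crystallises with the (S)-acid
Product: 3 1-phenylethylammonium (3S)-2,2-dimethyl-5-oxooxolane-3-carboxylate (the less soluble diastereomeric salt)
Conditions: 2 (1.0 equiv), EtOH, 60 °C → 5 °C; crystals recrystallised from EtOH until the rotation of a liberated sample stays constant
Reagents that add atoms: none
Why: Classical resolution by diastereomeric salt formation, in which the salts of the two acid enantiomers with one amine enantiomer differ in solubility, so fractional crystallisation should deliver the salt of the (S)-acid without touching any bond at the stereocentre.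

Step 2
Reactants: 3 1-phenylethylammonium (S)-terebate
Product: 4 (S)-terebic acid, (3S)-2,2-dimethyl-5-oxooxolane-3-carboxylic acid
Conditions: 1 M HCl, EtOAc, 0 °C → rt, aqueous phase saturated with NaCl
Reagents that add atoms: none
Why: Acid–base liberation in which the mineral acid protonates the carboxylate, the amine stays in water as its hydrochloride and the γ-lactone tolerates cold dilute acid.

Step 3
Reactants: 4 (S)-terebic acid
Product: 5 (4R)-4-(hydroxymethyl)-5,5-dimethyloxolan-2-one
Conditions: BH3·SMe2 (1.2 equiv), THF, 0 °C → rt; MeOH quench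
Reagents that add atoms: none
Why: Chemoselective borane reduction of a carboxylic acid, whose acyloxyborane is reduced much faster than the lactone carbonyl, under non-basic conditions that cannot enolise the stereocentre (the descriptor changes from S to R only because the priorities change).

Step 4
Reactants: 5 (4R)-4-(hydroxymethyl)-5,5-dimethyloxolan-2-one
Product: 6 (4R)-4-[(tert-butyldimethylsilyloxy)methyl]-5,5-dimethyloxolan-2-one
Conditions: TBSCl (1.2 equiv), imidazole (2.5 equiv), DMF, 0 °C → rt
Reagents that add atoms: tert-butyldimethylsilyl chloride, CC(C)(C)[Si](C)(C)Cl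
Why: Standard imidazole-mediated silylation of a primary alcohol, run directly after step 3 so that the hydroxymethyl lactone has no time to translactonise.

Step 5
Reactants: 6 (4R)-4-[(tert-butyldimethylsilyloxy)methyl]-5,5-dimethyloxolan-2-one
Product: 7 (4R)-4-[(tert-butyldimethylsilyloxy)methyl]-5,5-dimethyloxolan-2-ol (lactol, mixture of anomers)
Conditions: i-Bu2AlH (1.1 equiv), CH2Cl2, −78 °C; MeOH, aqueous potassium sodium tartrate
Reagents that add atoms: none
Why: Partial reduction of a γ-lactone to the lactol, in which the tetrahedral aluminium hemiacetal is stable at −78 °C and collapses only on work-up, so over-reduction is avoided and the silyl ether is untouched.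

Step 6
Reactants: 8 4-bromo-2-nitroaniline; 9 prenylboronic acid pinacol ester, 4,4,5,5-tetramethyl-2-(3-methylbut-2-enyl)-1,3,2-dioxaborolane
Product: 10 2-nitro-4-(3-methylbut-2-enyl)aniline
Conditions: PdCl2(IPent)(3-chloropyridine) (2 mol %; IPent = 1,3-bis[2,6-di(pentan-3-yl)phenyl]imidazol-2-ylidene), 5 M aqueous KOH (3 equiv), THF, 70 °C
Reagents that add atoms: none
Why: Suzuki–Miyaura allyl–aryl coupling in which the allylpalladium species equilibrates after transmetalation and the bulky N-heterocyclic carbene ligand steers reductive elimination to the unsubstituted allyl terminus, which should give the linear prenyl arene and not the 1,1-dimethylallyl isomer.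

Step 7
Reactants: 10 2-nitro-4-(3-methylbut-2-enyl)aniline
Product: 12 1-iodo-2-nitro-4-(3-methylbut-2-enyl)benzene, via arenediazonium tosylate 11 (not isolated)
Conditions: t-BuONO (1.3 equiv), p-TsOH·H2O (1.5 equiv), MeCN, 0 °C → rt; then KI (2.5 equiv), H2O, rt
Reagents that add atoms: potassium iodide, [K+].[I-]
Why: Diazotisation followed by copper-free Sandmeyer-type iododediazoniation, in which the alkyl nitrite with a sulfonic acid forms a stable arenediazonium tosylate without free nitrous acid or strong mineral acid that would attack the trisubstituted alkene, and iodide then replaces dinitrogen.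

Step 8
Reactants: 12 1-iodo-2-nitro-4-(3-methylbut-2-enyl)benzene
Product: 13 2-iodo-5-(3-methylbut-2-enyl)aniline
Conditions: Fe powder (5 equiv), NH4Cl (2 equiv), EtOH/H2O, 70 °C
Reagents that add atoms: none
Why: Béchamp-type nitro reduction by electron transfer from Fe under near-neutral conditions, which spares the aryl iodide and the isolated alkene that catalytic hydrogenation would attack.

Step 9
Reactants: 7 (4R)-4-[(tert-butyldimethylsilyloxy)methyl]-5,5-dimethyloxolan-2-ol; 13 2-iodo-5-(3-methylbut-2-enyl)aniline
Product: 15 (3R)-4-(tert-butyldimethylsilyloxy)-2-methyl-3-[6-(3-methylbut-2-enyl)-1H-indol-3-yl]butan-2-ol, via N-aryl enamine 14 (not isolated)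
Conditions: Pd(OAc)2 (10 mol %), DABCO (3 equiv), degassed DMF, 85 °C; 7 in slight excess (1.2 equiv)
Reagents that add atoms: none
Why: The open hydroxy-aldehyde tautomer of 7 condenses with the amino group of 13 to an imine whose enamine tautomer 14 already holds the N1–C2 bond, and oxidative addition of the C–I bond to zerovalent palladium generated from Pd(OAc)2 places an arylpalladium iodide beside that enamine. The nucleophilic enamine carbon is then arylated, either by carbopalladation of the C2=C3 bond and β-hydride elimination or by C-palladation to a six-membered azapalladacycle and reductive elimination, and loss of HI to DABCO with tautomerisation gives the aromatic indole. The closest known reaction type is the palladium-catalysed annulation of ortho-iodoanilines with enolisable aldehydes to 3-substituted indoles, an intramolecular Heck-type enamine arylation. The pyrrole ring closes as a five-membered ring through the C3–C3a bond, formally a 5-endo-trig arylation of the enamine or, in the palladacycle picture, a contraction from six to five members by reductive elimination. No stereocentre is created, and the existing one lies β to the aldehyde carbon, carries no hydrogen that an amine base can remove and is passed on unchanged. The step needs exclusive use of the C–I bond and one ring-fusion regiochemistry, both secured by iodine standing ortho to nitrogen and para to the prenyl group, while ligand-free palladium with a weak amine base leaves the trisubstituted alkene, the silyl ether and the tertiary alcohol alone.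

Step 10
Reactants: 15 (3R)-4-(tert-butyldimethylsilyloxy)-2-methyl-3-[6-(3-methylbut-2-enyl)-1H-indol-3-yl]butan-2-ol
Product: 16 (2R)-3-methyl-2-[6-(3-methylbut-2-enyl)-1H-indol-3-yl]butane-1,3-diol
Conditions: TBAF (1.5 equiv), THF, 0 °C → rt; aqueous work-up
Reagents that add atoms: none
Why: Fluoride-induced cleavage of the silyl ether, driven by the strength of the Si–F bond, under conditions that leave the indole, the prenyl group and the tertiary alcohol unchanged.

Step 11
Reactants: 16 (2R)-3-methyl-2-[6-(3-methylbut-2-enyl)-1H-indol-3-yl]butane-1,3-diol; 17 linoleic acid, (9Z,12Z)-octadeca-9,12-dienoic acid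
Product: 18 (2R)-3-hydroxy-3-methyl-2-[6-(3-methylbut-2-enyl)-1H-indol-3-yl]butyl (9Z,12Z)-octadeca-9,12-dienoate (target, CNP0180241.2)
Conditions: 17 (1.05 equiv), DCC (1.1 equiv), DMAP (0.1 equiv), CH2Cl2, 0 °C → rt, argon, dark
Reagents that add atoms: none
Why: Steglich esterification, in which the N-acylpyridinium ion formed from the O-acylisourea acylates the unhindered primary hydroxyl far faster than the tertiary hydroxyl or the non-basic indole N–H, and the neutral conditions keep the skipped (9Z,12Z)-diene from isomerising.

**Compound list**

1 | racemic terebic acid (2,2-dimethyl-5-oxooxolane-3-carboxylic acid) | CC1(C)OC(=O)CC1C(=O)O | starting material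
2 | 1-phenylethylamine (single enantiomer; amine stereocentre left unspecified in the SMILES of 2 and 3) | CC(N)c1ccccc1 | starting material
3 | 1-phenylethylammonium (3S)-2,2-dimethyl-5-oxooxolane-3-carboxylate | CC([NH3+])c1ccccc1.[O-]C(=O)[C@@H](C1)C(C)(C)OC1=O | intermediate
4 | (S)-terebic acid, (3S)-2,2-dimethyl-5-oxooxolane-3-carboxylic acid | OC(=O)[C@@H](C1)C(C)(C)OC1=O | intermediate
5 | (4R)-4-(hydroxymethyl)-5,5-dimethyloxolan-2-one | OC[C@@H](C1)C(C)(C)OC1=O | intermediate
6 | (4R)-4-[(tert-butyldimethylsilyloxy)methyl]-5,5-dimethyloxolan-2-one | CC(C)(C)[Si](C)(C)OC[C@@H](C1)C(C)(C)OC1=O | intermediate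
7 | (4R)-4-[(tert-butyldimethylsilyloxy)methyl]-5,5-dimethyloxolan-2-ol (anomeric mixture) | CC(C)(C)[Si](C)(C)OC[C@@H](C1)C(C)(C)OC1O | intermediate
8 | 4-bromo-2-nitroaniline | Nc1ccc(Br)cc1[N+](=O)[O-] | starting material
9 | prenylboronic acid pinacol ester | CC(C)=CCB1OC(C)(C)C(C)(C)O1 | starting material
10 | 2-nitro-4-(3-methylbut-2-enyl)aniline | Nc1ccc(CC=C(C)C)cc1[N+](=O)[O-] | intermediate
11 | 2-nitro-4-(3-methylbut-2-enyl)benzenediazonium 4-methylbenzenesulfonate (formed in the flask) | Cc1ccc(cc1)S(=O)(=O)[O-].N#[N+]c1ccc(CC=C(C)C)cc1[N+](=O)[O-] | intermediate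
12 | 1-iodo-2-nitro-4-(3-methylbut-2-enyl)benzene | Ic1ccc(CC=C(C)C)cc1[N+](=O)[O-] | intermediate
13 | 2-iodo-5-(3-methylbut-2-enyl)aniline | Nc1cc(CC=C(C)C)ccc1I | intermediate
14 | (3R)-4-(tert-butyldimethylsilyloxy)-3-{2-[2-iodo-5-(3-methylbut-2-enyl)anilino]ethenyl}-2-methylbutan-2-ol (N-aryl enamine, formed in the flask) | CC(C)(C)[Si](C)(C)OC[C@@H](C=CNc1cc(CC=C(C)C)ccc1I)C(C)(C)O | intermediate
15 | (3R)-4-(tert-butyldimethylsilyloxy)-2-methyl-3-[6-(3-methylbut-2-enyl)-1H-indol-3-yl]butan-2-ol | CC(C)(C)[Si](C)(C)OC[C@@H](c1c[nH]c2cc(CC=C(C)C)ccc12)C(C)(C)O | intermediate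
16 | (2R)-3-methyl-2-[6-(3-methylbut-2-enyl)-1H-indol-3-yl]butane-1,3-diol | OC[C@@H](c1c[nH]c2cc(CC=C(C)C)ccc12)C(C)(C)O | intermediate
17 | linoleic acid, (9Z,12Z)-octadeca-9,12-dienoic acid | CCCCC/C=C\C/C=C\CCCCCCCC(=O)O | starting material
18 | (2R)-3-hydroxy-3-methyl-2-[6-(3-methylbut-2-enyl)-1H-indol-3-yl]butyl (9Z,12Z)-octadeca-9,12-dienoate | CCCCC/C=C\C/C=C\CCCCCCCC(=O)OC[C@@H](c1c[nH]c2cc(CC=C(C)C)ccc12)C(C)(C)O | target

**Step count and risks**

Total step count: 11. Longest linear sequence: 8 steps (steps 1, 2, 3, 4, 5, 9, 10, 11); the aniline branch (steps 6, 7, 8) joins at step 9.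

Steps most likely to fail:

1. Step 9. The carbonyl partner may stay locked as the ring-closed lactol or as its cyclic N,O-acetal with the aniline, so that too little enamine meets the arylpalladium iodide and reductive loss of iodine from 13 takes over. The fallback sets out from lactone 6 and uses an aldehyde that cannot ring-close. Opening of 6 with MeNH(OMe)·HCl and AlMe3 (CH2Cl2, 0 °C → rt) should give the Weinreb amide (3R)-3-[(tert-butyldimethylsilyloxy)methyl]-4-hydroxy-N-methoxy-N,4-dimethylpentanamide F1. This is silylated at once with TESOTf and 2,6-lutidine to the triethylsilyl ether (3R)-3-[(tert-butyldimethylsilyloxy)methyl]-N-methoxy-N,4-dimethyl-4-(triethylsilyloxy)pentanamide F2. Reduction with i-Bu2AlH (THF, −78 °C) gives the open-chain aldehyde (3R)-3-[(tert-butyldimethylsilyloxy)methyl]-4-methyl-4-(triethylsilyloxy)pentanal F3. Annulation of F3 with 13 under the Pd(OAc)2/DABCO conditions gives the doubly silylated indole 3-[(2R)-1-(tert-butyldimethylsilyloxy)-3-methyl-3-(triethylsilyloxy)butan-2-yl]-6-(3-methylbut-2-enyl)-1H-indole F4. Excess TBAF removes both silyl groups, and the route is rejoined at diol 16.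

2. Step 7. The nitrosating agent or the sulfonic acid may attack the trisubstituted alkene (nitrosation, hydration), and aryl radicals formed during the iodide exchange may abstract hydrogen from the benzylic–allylic CH2. The fallback sets out from lactol 7 and introduces the prenyl group only after the ring is built. Annulation of 7 with commercial 5-bromo-2-iodoaniline (Nc1cc(Br)ccc1I) under the conditions of step 9, where ligand-free palladium should use only the C–I bond, gives the bromoindole (3R)-3-(6-bromo-1H-indol-3-yl)-4-(tert-butyldimethylsilyloxy)-2-methylbutan-2-ol F5. Suzuki–Miyaura coupling of F5 with boronate 9 under the conditions of step 6 rejoins the route at 15. Steps 6 to 8 are then not needed.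

3. Step 1. The solubility difference between the diastereomeric salts may be too small, or a solid solution may form, so that enantiomeric enrichment is slow or incomplete. The fallback sets out from racemic acid 1 and resolves later by chromatography. Reduction of 1 with BH3·SMe2 gives racemic 4-(hydroxymethyl)-5,5-dimethyloxolan-2-one F6, and TBSCl with imidazole gives racemic 4-[(tert-butyldimethylsilyloxy)methyl]-5,5-dimethyloxolan-2-one F7. Preparative chromatography of F7 on a polysaccharide-carbamate chiral stationary phase (supercritical CO2/i-PrOH) separates the enantiomers, and the (4R)-enantiomer rejoins the route at 6. Its configuration would be assigned by vibrational circular dichroism.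

Further compounds
F1 | step 9 | (3R)-3-[(tert-butyldimethylsilyloxy)methyl]-4-hydroxy-N-methoxy-N,4-dimethylpentanamide | CC(C)(C)[Si](C)(C)OC[C@@H](CC(=O)N(C)OC)C(C)(C)O
F2 | step 9 | (3R)-3-[(tert-butyldimethylsilyloxy)methyl]-N-methoxy-N,4-dimethyl-4-(triethylsilyloxy)pentanamide | CC(C)(C)[Si](C)(C)OC[C@@H](CC(=O)N(C)OC)C(C)(C)O[Si](CC)(CC)CC
F3 | step 9 | (3R)-3-[(tert-butyldimethylsilyloxy)methyl]-4-methyl-4-(triethylsilyloxy)pentanal | CC(C)(C)[Si](C)(C)OC[C@@H](CC=O)C(C)(C)O[Si](CC)(CC)CC
F4 | step 9 | 3-[(2R)-1-(tert-butyldimethylsilyloxy)-3-methyl-3-(triethylsilyloxy)butan-2-yl]-6-(3-methylbut-2-enyl)-1H-indole | CC(C)(C)[Si](C)(C)OC[C@@H](c1c[nH]c2cc(CC=C(C)C)ccc12)C(C)(C)O[Si](CC)(CC)CC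
F5 | step 7 | (3R)-3-(6-bromo-1H-indol-3-yl)-4-(tert-butyldimethylsilyloxy)-2-methylbutan-2-ol | CC(C)(C)[Si](C)(C)OC[C@@H](c1c[nH]c2cc(Br)ccc12)C(C)(C)O
F6 | step 1 | racemic 4-(hydroxymethyl)-5,5-dimethyloxolan-2-one | OCC1CC(=O)OC1(C)C
F7 | step 1 | racemic 4-[(tert-butyldimethylsilyloxy)methyl]-5,5-dimethyloxolan-2-one | CC(C)(C)[Si](C)(C)OCC1CC(=O)OC1(C)C
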